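**Retrosynthetic overview**
1. The target is an 8-prenylflavonol. Ring C is closed last by Algar–Flynn–Oyamada oxidation of a chalcone made from ring A acetophenone 14 and ring B aldehyde 10, followed by removal of three MOM groups.
2. In aldehyde 10 the CHO comes from Br/Li exchange and DMF at C5 of a 5,6-dibromochromene, and the 1,1-dimethylallyl group from a γ-selective Suzuki–Miyaura coupling at the less hindered C6–Br.
3. Key disconnection: the pyran ring of the 2,2-dimethylchromene is cut at C4–C4a and C2–C3. The enabling feature is that in ring B the pyran oxygen (on C3′) and the free 4′-OH sit on adjacent carbons, so O–CMe2 and the 4′-oxygen can be stored together as a 2,2-dimethyl-1,3-benzodioxole, a five-membered ring that is not in the target.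
4. Lewis-acid opening of that ring gives the aryl oxocarbenium ion (2-oxadiene C2′=C3′–O+=CMe2), which takes up ethyl vinyl ether as an acetylene equivalent in a formal [4+2]; loss of ethanol then gives the chromene. The C2v-symmetric 5,6-dibromo acetonide removes any regiochemical question.
5. Ring order: rings A and B are bought as arenes; pyran ring of the chromene (step 2); ring C of the flavonol (step 9).

Key step: step 2

Assumption: the target has no stereocentre, so no stereocontrol is needed; the one centre formed on the way (C4 of intermediate 4) is racemic and is removed within step 2.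

**Step 1**
Reactants: 1 2,2-dimethyl-1,3-benzodioxole
Product: 2 5,6-dibromo-2,2-dimethyl-1,3-benzodioxole
Conditions: NBS (2.2 equiv), MeCN, 0 → 50 °C
Reagents that add atoms: N-bromosuccinimide, O=C1CCC(=O)N1Br
Why: Electrophilic aromatic bromination, in which each acetal oxygen directs to its para position so that the bromines should enter at C5 and C6 and the symmetry is kept, while NBS avoids the strong acid that would cleave the ketal.

**Step 2**
Reactants: 2 5,6-dibromo-2,2-dimethyl-1,3-benzodioxole; 3 ethyl vinyl ether
Product: 5 5,6-dibromo-2,2-dimethyl-2H-chromen-8-ol, via 4-ethoxychromanol 4 (not isolated)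
Conditions: TiCl4 (1.5 equiv), CH2Cl2, −78 °C; then 3 (1.5 equiv, slow addition), −78 → 0 °C; H2O quench; crude 4, p-TsOH·H2O (cat.), toluene, 90 °C
Reagents that add atoms: none
Why: Proposed new method: TiCl4 binds the acetal oxygens and opens the benzodioxole to a titanium phenoxide and the aryl oxocarbenium ion ArO+=CMe2 (a cationic 2-oxadiene made of the arene C=C, the ether oxygen and the CMe2 carbon), whose CMe2 carbon is attacked by the β-carbon of ethyl vinyl ether; the resulting ethoxycarbenium ion is captured by the arene carbon ortho to the ether oxygen (6-exo-trig Friedel–Crafts closure of the pyran ring, the only ring closed), so that the C2–C3 and C4–C4a bonds form in one polar, stepwise formal [4+2], and acid-catalysed loss of ethanol from 4 through the benzylic cation stabilised by the ring oxygen gives the chromene. The closest known reaction types are the oxa-Povarov reaction of aryl oxocarbenium ions (from aldehyde-derived mixed aryl acetals) with alkenes, the Povarov reaction with enol ethers and the Lewis-acid opening of cyclic acetals by π-nucleophiles; new are the ketone-derived oxocarbenium ion and its release from a catechol acetonide. The only stereocentre formed (C4 of 4) is racemic and is destroyed in the elimination. Regioselectivity needs no control because 2 is C2v-symmetric (both C–O cleavages and both ortho carbons are equivalent) and the tether allows only six-membered closure next to the ether oxygen; premixing 2 with TiCl4 and slow addition of 3 should suppress oligomerisation of the vinyl ether, and the neighbouring titanium phenoxide can hold the ethoxycarbenium ion reversibly as a seven-membered acetal until the ring closes.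

**Step 3**
Reactants: 5 5,6-dibromo-2,2-dimethyl-2H-chromen-8-ol
Product: 6 5,6-dibromo-8-(methoxymethoxy)-2,2-dimethyl-2H-chromene
Conditions: MOMCl, i-Pr2NEt, CH2Cl2, 0 °C → rt
Reagents that add atoms: chloromethyl methyl ether, COCCl
Why: O-alkylation of the phenol (MOM protection), which masks the acidic OH before the organometallic steps and is stable to base, palladium and organolithium.

**Step 4**
Reactants: 6 5,6-dibromo-8-(methoxymethoxy)-2,2-dimethyl-2H-chromene; 7 prenylboronic acid pinacol ester
Product: 8 5-bromo-8-(methoxymethoxy)-2,2-dimethyl-6-(2-methylbut-3-en-2-yl)-2H-chromene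
Conditions: Pd(OAc)2 (cat.), t-BuXPhos (cat.), K3PO4, THF/H2O, 40 °C
Reagents that add atoms: none
Why: Ligand-controlled γ-selective Suzuki–Miyaura coupling of an allylboronate, in which oxidative addition should prefer the C6–Br (one ortho substituent) over the C5–Br wedged between bromine and the ring-fusion carbon, and SE2′ transmetalation with fast reductive elimination from the bulky phosphine complex should deliver the tertiary carbon (the quaternary centre is not stereogenic).

**Step 5**
Reactants: 8 5-bromo-8-(methoxymethoxy)-2,2-dimethyl-6-(2-methylbut-3-en-2-yl)-2H-chromene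
Product: 10 8-(methoxymethoxy)-2,2-dimethyl-6-(2-methylbut-3-en-2-yl)-2H-chromene-5-carbaldehyde, via aryllithium 9 (not isolated)
Conditions: n-BuLi, THF, −78 °C; then DMF, −78 → 0 °C; H2O
Reagents that add atoms: N,N-dimethylformamide, CN(C)C=O
Why: Bromine–lithium exchange followed by formylation with DMF, since exchange is much faster than ortho-lithiation beside the OMOM group and the hindered aryllithium 9 should still add to the small electrophile.

**Step 6**
Reactants: 11 2,4,6-trihydroxyacetophenone; 12 prenyl bromide
Product: 13 1-[2,4,6-trihydroxy-3-(3-methylbut-2-en-1-yl)phenyl]ethanone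
Conditions: DBU, THF, 0 °C → rt
Reagents that add atoms: none
Why: C-alkylation of the phloroglucinol-type phenoxide (nuclear C-prenylation), where the symmetry of 11 makes the two free ring positions equivalent so that only one mono-C-prenyl isomer can form.

**Step 7**
Reactants: 13 1-[2,4,6-trihydroxy-3-(3-methylbut-2-en-1-yl)phenyl]ethanone
Product: 14 1-[2-hydroxy-4,6-bis(methoxymethoxy)-3-(3-methylbut-2-en-1-yl)phenyl]ethanone
Conditions: MOMCl (2.2 equiv), i-Pr2NEt, CH2Cl2, 0 °C → rt
Reagents that add atoms: chloromethyl methyl ether, COCCl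
Why: MOM protection of phenols, in which the 4-OH and the less hindered 6-OH should react while the 2-OH, hydrogen-bonded to the ketone and flanked by the prenyl group, is expected to stay free as required for the 8-prenyl series (the regioisomer would be removed by chromatography).

**Step 8**
Reactants: 14 1-[2-hydroxy-4,6-bis(methoxymethoxy)-3-(3-methylbut-2-en-1-yl)phenyl]ethanone; 10 8-(methoxymethoxy)-2,2-dimethyl-6-(2-methylbut-3-en-2-yl)-2H-chromene-5-carbaldehyde
Product: 15 (E)-1-[2-hydroxy-4,6-bis(methoxymethoxy)-3-(3-methylbut-2-en-1-yl)phenyl]-3-[8-(methoxymethoxy)-2,2-dimethyl-6-(2-methylbut-3-en-2-yl)-2H-chromen-5-yl]prop-2-en-1-one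
Conditions: KOH, EtOH/H2O, rt → 50 °C
Reagents that add atoms: none
Why: Claisen–Schmidt condensation, in which the non-enolisable aldehyde can only be the acceptor and base-mediated dehydration should give the E-enone under thermodynamic control, with warming foreseen for the hindered, twisted formyl group.

**Step 9**
Reactants: 15 the E-chalcone
Product: 16 3-hydroxy-5,7-bis(methoxymethoxy)-2-[8-(methoxymethoxy)-2,2-dimethyl-6-(2-methylbut-3-en-2-yl)-2H-chromen-5-yl]-8-(3-methylbut-2-en-1-yl)-4H-chromen-4-one
Conditions: 30% H2O2, aq. NaOH, MeOH/THF, 0 °C → rt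
Reagents that add atoms: hydrogen peroxide, OO
Why: Algar–Flynn–Oyamada oxidative cyclisation, in which alkaline H2O2 attacks only the enone, the 2′-phenoxide closes ring C at the β-carbon and the 3-OH is introduced in the same operation, while the prenyl, vinyl and chromene alkenes are not electrophilic and should stay untouched.

**Step 10**
Reactants: 16 the tris-MOM flavonol
Product: 17 3,5,7-trihydroxy-2-[8-hydroxy-2,2-dimethyl-6-(2-methylbut-3-en-2-yl)-2H-chromen-5-yl]-8-(3-methylbut-2-en-1-yl)-4H-chromen-4-one (target)
Conditions: 3 M HCl, MeOH, 50 °C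
Reagents that add atoms: none
Why: Acid-catalysed acetal exchange (MOM cleavage) in methanol, where mild acid and moderate temperature should leave the prenyl group, the 1,1-dimethylallyl group and the chromene intact.

**Compound list**
1 | 2,2-dimethyl-1,3-benzodioxole | CC1(C)Oc2ccccc2O1 | starting material
2 | 5,6-dibromo-2,2-dimethyl-1,3-benzodioxole | CC1(C)Oc2cc(Br)c(Br)cc2O1 | intermediate
3 | ethyl vinyl ether | C=COCC | starting material
4 | 5,6-dibromo-4-ethoxy-2,2-dimethylchroman-8-ol (racemic, not isolated) | CCOC1CC(C)(C)Oc2c(O)cc(Br)c(Br)c21 | intermediate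
5 | 5,6-dibromo-2,2-dimethyl-2H-chromen-8-ol | CC1(C)C=Cc2c(Br)c(Br)cc(O)c2O1 | intermediate
6 | 5,6-dibromo-8-(methoxymethoxy)-2,2-dimethyl-2H-chromene | COCOc1cc(Br)c(Br)c2c1OC(C)(C)C=C2 | intermediate
7 | prenylboronic acid pinacol ester | CC(C)=CCB1OC(C)(C)C(C)(C)O1 | starting material
8 | 5-bromo-8-(methoxymethoxy)-2,2-dimethyl-6-(2-methylbut-3-en-2-yl)-2H-chromene | COCOc1cc(C(C)(C)C=C)c(Br)c2c1OC(C)(C)C=C2 | intermediate
9 | [8-(methoxymethoxy)-2,2-dimethyl-6-(2-methylbut-3-en-2-yl)-2H-chromen-5-yl]lithium (not isolated) | COCOc1cc(C(C)(C)C=C)c([Li])c2c1OC(C)(C)C=C2 | intermediate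
10 | 8-(methoxymethoxy)-2,2-dimethyl-6-(2-methylbut-3-en-2-yl)-2H-chromene-5-carbaldehyde | COCOc1cc(C(C)(C)C=C)c(C=O)c2c1OC(C)(C)C=C2 | intermediate
11 | 2,4,6-trihydroxyacetophenone | CC(=O)c1c(O)cc(O)cc1O | starting material
12 | prenyl bromide | CC(C)=CCBr | starting material
13 | 1-[2,4,6-trihydroxy-3-(3-methylbut-2-en-1-yl)phenyl]ethanone | CC(=O)c1c(O)cc(O)c(CC=C(C)C)c1O | intermediate
14 | 1-[2-hydroxy-4,6-bis(methoxymethoxy)-3-(3-methylbut-2-en-1-yl)phenyl]ethanone | CC(=O)c1c(OCOC)cc(OCOC)c(CC=C(C)C)c1O | intermediate
15 | E-chalcone from 14 and 10 | COCOc1cc(C(C)(C)C=C)c(/C=C/C(=O)c3c(OCOC)cc(OCOC)c(CC=C(C)C)c3O)c2c1OC(C)(C)C=C2 | intermediate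
16 | tris-MOM flavonol | COCOc1cc(C(C)(C)C=C)c(-c3oc4c(CC=C(C)C)c(OCOC)cc(OCOC)c4c(=O)c3O)c2c1OC(C)(C)C=C2 | intermediate
17 | CNP0241222.0 | C=CC(C)(C)c1cc(O)c2c(c1-c1oc3c(CC=C(C)C)c(O)cc(O)c3c(=O)c1O)C=CC(C)(C)O2 | target

**Step count**
Total steps: 10. Longest linear sequence: 8 (steps 1–5, then 8–10); steps 6–7 form the second branch.

**Steps most likely to fail**

Step 2 (proposed new method). Closure onto the ortho carbon, which is deactivated by two bromines, may be slower than two competing processes: further ionisation of the tertiary aryl ether with loss of the carbon chain back to the catecholate, and cationic oligomerisation of the vinyl ether. The fallback uses known chemistry and sets out from 2. Hydrolysis of the ketal (aq. CF3CO2H, THF, 50 °C) would give 4,5-dibromobenzene-1,2-diol F1. Mono-O-alkylation with 3-chloro-3-methylbut-1-yne (CuCl2 cat., DBU, MeCN, 0 °C) would give 4,5-dibromo-2-[(2-methylbut-3-yn-2-yl)oxy]phenol F2. Heating (N,N-diethylaniline, 190 °C) should then bring about aromatic propargyl Claisen rearrangement, 1,5-hydrogen shift and oxa-6π electrocyclisation, and the route is rejoined at 5.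

Step 4. The tertiary σ-allylpalladium intermediate may isomerise to the primary one before reductive elimination beside the ortho bromine, which would erode γ-selectivity, and oxidative addition may be poorly discriminated between the two bromides. The fallback sets out from 6 and builds the quaternary carbon without an allyl transposition. Palladium-catalysed α-arylation of methyl isobutyrate (Pd(dba)2, P(t-Bu)3, LiNCy2, toluene, rt) would give methyl 2-[5-bromo-8-(methoxymethoxy)-2,2-dimethyl-2H-chromen-6-yl]-2-methylpropanoate F3. Partial reduction (i-Bu2AlH, CH2Cl2, −78 °C) would give 2-[5-bromo-8-(methoxymethoxy)-2,2-dimethyl-2H-chromen-6-yl]-2-methylpropanal F4. Wittig methylenation (Ph3P=CH2, THF, 0 °C) returns to the route at 8.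

Step 9. After epoxidation of the enone, the phenoxide may attack the α-carbon (five-membered closure, aurone pathway) instead of the hindered β-carbon; this is favoured by the 6′-alkoxy group and by the twisted, doubly ortho-substituted ring B. The fallback sets out from 15 and separates ring closure from oxidation. Oxa-Michael cyclisation (NaOAc, EtOH, reflux), where only six-membered closure is possible, would give the racemic flavanone F5. Dehydrogenation (DDQ, dioxane, 90 °C) would give the flavone F6. C3-lithiation, borylation and oxidation (LiN(i-Pr)2, THF, −78 °C; B(OMe)3; then H2O2, AcOH) returns to the route at 16.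

**Further compounds**
F1 | step 2 | 4,5-dibromobenzene-1,2-diol | Oc1cc(Br)c(Br)cc1O
F2 | step 2 | 4,5-dibromo-2-[(2-methylbut-3-yn-2-yl)oxy]phenol | C#CC(C)(C)Oc1cc(Br)c(Br)cc1O
F3 | step 4 | methyl 2-[5-bromo-8-(methoxymethoxy)-2,2-dimethyl-2H-chromen-6-yl]-2-methylpropanoate | COCOc1cc(C(C)(C)C(=O)OC)c(Br)c2c1OC(C)(C)C=C2
F4 | step 4 | 2-[5-bromo-8-(methoxymethoxy)-2,2-dimethyl-2H-chromen-6-yl]-2-methylpropanal | COCOc1cc(C(C)(C)C=O)c(Br)c2c1OC(C)(C)C=C2
F5 | step 9 | racemic 5,7-bis(methoxymethoxy)-2-[8-(methoxymethoxy)-2,2-dimethyl-6-(2-methylbut-3-en-2-yl)-2H-chromen-5-yl]-8-(3-methylbut-2-en-1-yl)chroman-4-one | COCOc1cc(C(C)(C)C=C)c(C3CC(=O)c4c(OCOC)cc(OCOC)c(CC=C(C)C)c4O3)c2c1OC(C)(C)C=C2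
F6 | step 9 | 5,7-bis(methoxymethoxy)-2-[8-(methoxymethoxy)-2,2-dimethyl-6-(2-methylbut-3-en-2-yl)-2H-chromen-5-yl]-8-(3-methylbut-2-en-1-yl)-4H-chromen-4-one | COCOc1cc(C(C)(C)C=C)c(-c3cc(=O)c4c(OCOC)cc(OCOC)c(CC=C(C)C)c4o3)c2c1OC(C)(C)C=C2
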